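**Retrosynthetic overview**
1. The target comes from global hydrogenolysis of a benzyl/ketal-protected dimer that already carries both tri-O-benzylgalloyl esters. The esters go onto the only two free hydroxyls (ring F C3–OH, ring E C3′–OH); the ring C C3 oxygen stays benzylated.
2. Key disconnection: both pyran rings are cut at C4–C4a. Rings C and F close together by two intramolecular Friedel–Crafts alkylations of one acyclic precursor: a ring D benzylic carbinol becomes C4 of ring C (onto ring A), and a terminal epoxide CH2 becomes C4 of ring F (onto ring D).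
3. Ring D is a 4-substituted 3,5-bis(benzyloxy)phenyl ether, so its two free ortho carbons are equivalent and only the 4→6 connectivity can form. The carbinol is made by adding the ring D aryllithium to an α-benzyloxy aldehyde.
4. Both halves are threo β-aryloxy-α-hydroxy esters, made by Z-selective olefination, Jacobsen epoxidation and phenoxide opening (inversion) of the cis-glycidic esters. This fixes C2/C3 of both units; C4 is fixed during ring closure.
5. Ring order: rings A, B, D, E and the galloyl rings are bought; a temporary benzodioxole ring protects ring E first; ring C then ring F are formed last, in the same flask.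

Ring letters: upper unit A (phloroglucinol), B (4-hydroxyphenyl), C (pyran); lower unit D (phloroglucinol), E (pyrogallol), F (pyran).
Assumption: all benzyl-protected aromatic building blocks used as starting materials are taken as inexpensive catalogue compounds.

**Step 1**
Reactants: 1 3,4,5-trihydroxybenzaldehyde
Product: 3 2,2-diphenyl-7-(prop-2-en-1-yloxy)-1,3-benzodioxole-5-carbaldehyde, via hydroxy ketal aldehyde 2 (not isolated)
Conditions: Ph2CCl2 (1.1 equiv), K2CO3 (4 equiv), MeCN, rt; then allyl bromide (1.5 equiv), 60 °C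
Reagents that add atoms: dichlorodiphenylmethane ClC(Cl)(c1ccccc1)c1ccccc1; allyl bromide C=CCBr
Why: Only the vicinal 3,4-diol can bridge the diphenylmethylene carbon (double Williamson-type ketalisation), which leaves one meta hydroxyl that is then allylated in the same basic medium (Williamson ether synthesis), so the later gallate position is marked; no stereocentre is formed.

**Step 2**
Reactants: 3 2,2-diphenyl-7-(prop-2-en-1-yloxy)-1,3-benzodioxole-5-carbaldehyde; 4 ethyl 2-(diphenoxyphosphoryl)acetate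
Product: 5 ethyl (2Z)-3-[2,2-diphenyl-7-(prop-2-en-1-yloxy)-1,3-benzodioxol-5-yl]prop-2-enoate
Conditions: NaH, THF, −78 °C to 0 °C
Reagents that add atoms: none
Why: Horner–Wadsworth–Emmons olefination with the Ando diaryl phosphonate is kinetically Z-selective with aromatic aldehydes, giving the cis alkene that is the source of the 2,3-cis relationship in ring F; the minor E ester is removed by chromatography.

**Step 3**
Reactants: 5 ethyl (2Z)-3-[2,2-diphenyl-7-(prop-2-en-1-yloxy)-1,3-benzodioxol-5-yl]prop-2-enoate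
Product: 6 ethyl (2S,3S)-3-[2,2-diphenyl-7-(prop-2-en-1-yloxy)-1,3-benzodioxol-5-yl]oxirane-2-carboxylate
Conditions: (S,S)-(salen)MnCl = chloro[(S,S)-N,N'-bis(3,5-di-tert-butylsalicylidene)cyclohexane-1,2-diaminato]manganese (trivalent manganese, 5 mol%), 4-phenylpyridine N-oxide (25 mol%), aq. NaOCl buffered with Na2HPO4 (pH 11.3), CH2Cl2, 0 °C
Reagents that add atoms: sodium hypochlorite [Na+].[O-]Cl
Why: Jacobsen–Katsuki epoxidation, for which cis-cinnamate esters are among the best substrates; the (S,S)-salen ligand directs oxygen transfer to the alkene face that gives the (2S,3S)-cis-glycidate, so both stereocentres are set by the catalyst.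

**Step 4**
Reactants: 7 3,5-bis(benzyloxy)phenol
Product: 8 3,5-bis(benzyloxy)-4-bromophenol
Conditions: NBS (1.0 equiv), DMF, −20 °C
Reagents that add atoms: N-bromosuccinimide O=C1CCC(=O)N1Br
Why: Electrophilic aromatic bromination in polar DMF is directed para by the free hydroxyl, giving the symmetric 4-bromide (the minor ortho isomer is separated); no stereocentre is formed.

**Step 5**
Reactants: 6 ethyl (2S,3S)-3-[2,2-diphenyl-7-(prop-2-en-1-yloxy)-1,3-benzodioxol-5-yl]oxirane-2-carboxylate; 8 3,5-bis(benzyloxy)-4-bromophenol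
Product: 9 ethyl (2S,3R)-3-[3,5-bis(benzyloxy)-4-bromophenoxy]-3-[2,2-diphenyl-7-(prop-2-en-1-yloxy)-1,3-benzodioxol-5-yl]-2-hydroxypropanoate
Conditions: Cs2CO3 (0.3 equiv), DMF, 50 °C
Reagents that add atoms: none
Why: Base-mediated SN2 opening of the glycidic ester by the phenoxide at the benzylic C3 (attack at C2 is disfavoured next to the ester) goes with inversion (3S to 3R), turning the cis-epoxide into the threo aryl ether whose two centres map onto C3 and C2 of ring F.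

**Step 6**
Reactants: 9 ethyl (2S,3R)-3-[3,5-bis(benzyloxy)-4-bromophenoxy]-3-[2,2-diphenyl-7-(prop-2-en-1-yloxy)-1,3-benzodioxol-5-yl]-2-hydroxypropanoate
Product: 10 (2R,3R)-3-[3,5-bis(benzyloxy)-4-bromophenoxy]-3-[2,2-diphenyl-7-(prop-2-en-1-yloxy)-1,3-benzodioxol-5-yl]propane-1,2-diol
Conditions: LiBH4, THF, 0 °C to rt
Reagents that add atoms: none
Why: Chemoselective hydride reduction of the ester to the primary alcohol leaves aryl bromide, ketal and allyl ether alone and does not touch the stereocentres (the C2 descriptor changes only because the CIP priorities change).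

**Step 7**
Reactants: 10 (2R,3R)-3-[3,5-bis(benzyloxy)-4-bromophenoxy]-3-[2,2-diphenyl-7-(prop-2-en-1-yloxy)-1,3-benzodioxol-5-yl]propane-1,2-diol
Product: 12 (2R)-2-{(R)-[3,5-bis(benzyloxy)-4-bromophenoxy][2,2-diphenyl-7-(prop-2-en-1-yloxy)-1,3-benzodioxol-5-yl]methyl}oxirane, via primary tosylate 11 (not isolated)
Conditions: NaH (2.2 equiv), N-tosylimidazole (1.05 equiv), THF, 0 °C to rt
Reagents that add atoms: none
Why: One-pot selective sulfonylation of the primary alkoxide followed by intramolecular Williamson displacement by the secondary alkoxide gives the terminal epoxide; no bond to either stereocentre is broken, so both are retained.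

**Step 8**
Reactants: 13 4-(benzyloxy)benzaldehyde; 4 ethyl 2-(diphenoxyphosphoryl)acetate
Product: 14 ethyl (2Z)-3-[4-(benzyloxy)phenyl]prop-2-enoate
Conditions: NaH, THF, −78 °C to 0 °C
Reagents that add atoms: none
Why: Z-selective Horner–Wadsworth–Emmons olefination (Ando phosphonate) as in step 2, giving the cis alkene that becomes the 2,3-cis relationship of ring C.

**Step 9**
Reactants: 14 ethyl (2Z)-3-[4-(benzyloxy)phenyl]prop-2-enoate
Product: 15 ethyl (2S,3S)-3-[4-(benzyloxy)phenyl]oxirane-2-carboxylate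
Conditions: (S,S)-(salen)MnCl (trivalent manganese, 5 mol%), 4-phenylpyridine N-oxide (25 mol%), aq. NaOCl buffered with Na2HPO4 (pH 11.3), CH2Cl2, 0 °C
Reagents that add atoms: sodium hypochlorite [Na+].[O-]Cl
Why: Jacobsen–Katsuki epoxidation of the cis-cinnamate, with the same catalyst enantiomer as in step 3, sets both stereocentres of the (2S,3S)-cis-glycidate by catalyst control.

**Step 10**
Reactants: 15 ethyl (2S,3S)-3-[4-(benzyloxy)phenyl]oxirane-2-carboxylate; 7 3,5-bis(benzyloxy)phenol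
Product: 16 ethyl (2S,3R)-3-[3,5-bis(benzyloxy)phenoxy]-3-[4-(benzyloxy)phenyl]-2-hydroxypropanoate
Conditions: Cs2CO3 (0.3 equiv), DMF, 40 °C
Reagents that add atoms: none
Why: SN2 opening of the glycidic ester at the benzylic carbon by the phenoxide with inversion (3S to 3R) creates the ring A aryl ether (future O1–C2 bond); the Lewis-acid-free, polar aprotic medium favours O- over C-alkylation and suppresses ionisation of the 4-alkoxybenzylic centre.

**Step 11**
Reactants: 16 ethyl (2S,3R)-3-[3,5-bis(benzyloxy)phenoxy]-3-[4-(benzyloxy)phenyl]-2-hydroxypropanoate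
Product: 17 ethyl (2S,3R)-2-(benzyloxy)-3-[3,5-bis(benzyloxy)phenoxy]-3-[4-(benzyloxy)phenyl]propanoate
Conditions: BnBr, Ag2O, CH2Cl2, rt, dark
Reagents that add atoms: benzyl bromide BrCc1ccccc1
Why: Silver-oxide-mediated Williamson benzylation (Purdie conditions) alkylates the α-hydroxyl without a strong base, avoiding β-elimination of the aryloxide and epimerisation; this benzyl group later keeps the ring C C3 oxygen from being galloylated.

**Step 12**
Reactants: 17 ethyl (2S,3R)-2-(benzyloxy)-3-[3,5-bis(benzyloxy)phenoxy]-3-[4-(benzyloxy)phenyl]propanoate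
Product: 18 (2S,3R)-2-(benzyloxy)-3-[3,5-bis(benzyloxy)phenoxy]-3-[4-(benzyloxy)phenyl]propanal
Conditions: i-Bu2AlH (1.1 equiv), CH2Cl2, −78 °C; aq. KNaC4H4O6 work-up
Reagents that add atoms: none
Why: Partial reduction of the α-alkoxy ester stops at the chelated tetrahedral aluminium hemiacetal, which releases the aldehyde on work-up; the α-centre is not epimerised under these non-basic conditions.

**Step 13**
Reactants: 12 (2R)-2-{(R)-[3,5-bis(benzyloxy)-4-bromophenoxy][2,2-diphenyl-7-(prop-2-en-1-yloxy)-1,3-benzodioxol-5-yl]methyl}oxirane; 18 (2S,3R)-2-(benzyloxy)-3-[3,5-bis(benzyloxy)phenoxy]-3-[4-(benzyloxy)phenyl]propanal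
Product: 20 (1RS,2R,3R)-2-(benzyloxy)-3-[3,5-bis(benzyloxy)phenoxy]-3-[4-(benzyloxy)phenyl]-1-{2,6-bis(benzyloxy)-4-[(R)-[2,2-diphenyl-7-(prop-2-en-1-yloxy)-1,3-benzodioxol-5-yl][(2R)-oxiran-2-yl]methoxy]phenyl}propan-1-ol, via aryllithium 19 (not isolated)
Conditions: n-BuLi (1.05 equiv), THF, −78 °C, 10 min; then 18, −78 °C; aq. NaHCO3
Reagents that add atoms: none
Why: Bromine–lithium exchange on the doubly ortho-alkoxylated aryl bromide is much faster than attack on the terminal epoxide at −78 °C, and the aryllithium then adds 1,2 to the aldehyde; the new carbinol centre forms as a mixture on purpose, because it is ionised in the next step.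

**Step 14**
Reactants: 20 (1RS,2R,3R)-2-(benzyloxy)-3-[3,5-bis(benzyloxy)phenoxy]-3-[4-(benzyloxy)phenyl]-1-{2,6-bis(benzyloxy)-4-[(R)-[2,2-diphenyl-7-(prop-2-en-1-yloxy)-1,3-benzodioxol-5-yl][(2R)-oxiran-2-yl]methoxy]phenyl}propan-1-ol
Product: 22 (2R,3R)-5,7-bis(benzyloxy)-6-{(2R,3R)-3,5,7-tris(benzyloxy)-2-[4-(benzyloxy)phenyl]-3,4-dihydro-2H-chromen-4-yl}-2-[2,2-diphenyl-7-(prop-2-en-1-yloxy)-1,3-benzodioxol-5-yl]-3,4-dihydro-2H-chromen-3-ol (upper C4 aryl trans to C3 benzyloxy; 4β→6), via ring-C-closed epoxide 21 (not isolated)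
Conditions: 1,1,1,3,3,3-hexafluoropropan-2-ol (HFIP, 0.005 M), 0 °C to rt; then NaHCO3
Reagents that add atoms: none
Why: Proposed new method: in the ionising, non-nucleophilic solvent the 2,4,6-trioxygenated benzylic alcohol loses water to a ring D stabilised cation that is captured in a 6-membered closure by the tethered ortho carbon of ring A (ring C forms; the C3–H eclipses the bulky aryl to avoid allylic 1,3-strain and the tether forces attack from the C2 side, so the new C4 centre is 3,4-trans, which is also the thermodynamic 4β isomer), after which ring D, nucleophilic again, opens the hydrogen-bond-activated terminal epoxide at CH2 in a 6-endo epoxy-arene cyclisation with C3′ untouched (ring F forms; only the 4→6 connectivity is possible because both ortho carbons of ring D are equivalent); the closest known reactions are dehydrative Friedel–Crafts alkylations of electron-rich benzylic alcohols in HFIP and the HFIP-promoted Friedel–Crafts cyclisation of aryl glycidyl ethers to chroman-3-ols.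

**Step 15**
Reactants: 22 (the ring E allyl ether dimer from step 14)
Product: 23 (2R,3R)-5,7-bis(benzyloxy)-6-{(2R,3R)-3,5,7-tris(benzyloxy)-2-[4-(benzyloxy)phenyl]-3,4-dihydro-2H-chromen-4-yl}-2-(7-hydroxy-2,2-diphenyl-1,3-benzodioxol-5-yl)-3,4-dihydro-2H-chromen-3-ol (4β→6)
Conditions: Pd(PPh3)4 (5 mol%, zerovalent palladium), morpholine (5 equiv), THF, rt
Reagents that add atoms: none
Why: Tsuji–Trost deallylation: zerovalent palladium ionises the allyl aryl ether to a π-allyl complex that is captured by morpholine, freeing the ring E phenol without touching benzyl ethers or the ketal.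

**Step 16**
Reactants: 23 (the diol from step 15); 24 3,4,5-tris(benzyloxy)benzoic acid
Product: 25 (2R,3R)-5,7-bis(benzyloxy)-6-{(2R,3R)-3,5,7-tris(benzyloxy)-2-[4-(benzyloxy)phenyl]-3,4-dihydro-2H-chromen-4-yl}-2-(2,2-diphenyl-7-{[3,4,5-tris(benzyloxy)benzoyl]oxy}-1,3-benzodioxol-5-yl)-3,4-dihydro-2H-chromen-3-yl 3,4,5-tris(benzyloxy)benzoate (4β→6)
Conditions: 24 (2.5 equiv), DCC, DMAP, CH2Cl2, rt
Reagents that add atoms: none
Why: Steglich esterification acylates the only two free hydroxyls, the ring F C3 alcohol and the ring E phenol, in one pass; the ring C oxygen is benzylated and stays unacylated.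

**Step 17**
Reactants: 25 (the protected bis-gallate from step 16)
Product: 26 epiafzelechin-(4β→6)-epigallocatechin 3,3′-di-O-gallate
Conditions: H2 (1 atm), Pd(OH)2 on carbon, THF/MeOH, rt
Reagents that add atoms: none
Why: Catalytic hydrogenolysis cleaves all twelve benzyl ethers and the diphenylmethylene ketal in one operation, while the esters, the interflavan bond and all five stereocentres are untouched.

**Compound list**
1 | 3,4,5-trihydroxybenzaldehyde | O=Cc1cc(O)c(O)c(O)c1 | starting material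
2 | 7-hydroxy-2,2-diphenyl-1,3-benzodioxole-5-carbaldehyde | O=Cc1cc(O)c2OC(c3ccccc3)(c3ccccc3)Oc2c1 | intermediate
3 | 2,2-diphenyl-7-(prop-2-en-1-yloxy)-1,3-benzodioxole-5-carbaldehyde | O=Cc1cc(OCC=C)c2OC(c3ccccc3)(c3ccccc3)Oc2c1 | intermediate
4 | ethyl 2-(diphenoxyphosphoryl)acetate | CCOC(=O)CP(=O)(Oc1ccccc1)Oc1ccccc1 | starting material
5 | ethyl (2Z)-3-[2,2-diphenyl-7-(prop-2-en-1-yloxy)-1,3-benzodioxol-5-yl]prop-2-enoate | CCOC(=O)/C=C\c1cc(OCC=C)c2OC(c3ccccc3)(c3ccccc3)Oc2c1 | intermediate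
6 | ethyl (2S,3S)-3-[2,2-diphenyl-7-(prop-2-en-1-yloxy)-1,3-benzodioxol-5-yl]oxirane-2-carboxylate | CCOC(=O)[C@H]1O[C@H]1c1cc(OCC=C)c2OC(c3ccccc3)(c3ccccc3)Oc2c1 | intermediate
7 | 3,5-bis(benzyloxy)phenol | Oc1cc(OCc2ccccc2)cc(OCc2ccccc2)c1 | starting material
8 | 3,5-bis(benzyloxy)-4-bromophenol | Oc1cc(OCc2ccccc2)c(Br)c(OCc2ccccc2)c1 | intermediate
9 | ethyl (2S,3R)-3-[3,5-bis(benzyloxy)-4-bromophenoxy]-3-[2,2-diphenyl-7-(prop-2-en-1-yloxy)-1,3-benzodioxol-5-yl]-2-hydroxypropanoate | Brc1c(OCc2ccccc2)cc(O[C@H](c2cc(OCC=C)c3OC(c4ccccc4)(c4ccccc4)Oc3c2)[C@H](O)C(=O)OCC)cc1OCc1ccccc1 | intermediate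
10 | (2R,3R)-3-[3,5-bis(benzyloxy)-4-bromophenoxy]-3-[2,2-diphenyl-7-(prop-2-en-1-yloxy)-1,3-benzodioxol-5-yl]propane-1,2-diol | Brc1c(OCc2ccccc2)cc(O[C@H](c2cc(OCC=C)c3OC(c4ccccc4)(c4ccccc4)Oc3c2)[C@H](O)CO)cc1OCc1ccccc1 | intermediate
11 | (2R,3R)-3-[3,5-bis(benzyloxy)-4-bromophenoxy]-3-[2,2-diphenyl-7-(prop-2-en-1-yloxy)-1,3-benzodioxol-5-yl]-2-hydroxypropyl 4-methylbenzenesulfonate | Brc1c(OCc2ccccc2)cc(O[C@H](c2cc(OCC=C)c3OC(c4ccccc4)(c4ccccc4)Oc3c2)[C@H](O)COS(=O)(=O)c2ccc(C)cc2)cc1OCc1ccccc1 | intermediate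
12 | (2R)-2-{(R)-[3,5-bis(benzyloxy)-4-bromophenoxy][2,2-diphenyl-7-(prop-2-en-1-yloxy)-1,3-benzodioxol-5-yl]methyl}oxirane | Brc1c(OCc2ccccc2)cc(O[C@H](c2cc(OCC=C)c3OC(c4ccccc4)(c4ccccc4)Oc3c2)[C@H]2CO2)cc1OCc1ccccc1 | intermediate
13 | 4-(benzyloxy)benzaldehyde | O=Cc1ccc(OCc2ccccc2)cc1 | starting material
14 | ethyl (2Z)-3-[4-(benzyloxy)phenyl]prop-2-enoate | CCOC(=O)/C=C\c1ccc(OCc2ccccc2)cc1 | intermediate
15 | ethyl (2S,3S)-3-[4-(benzyloxy)phenyl]oxirane-2-carboxylate | CCOC(=O)[C@H]1O[C@H]1c1ccc(OCc2ccccc2)cc1 | intermediate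
16 | ethyl (2S,3R)-3-[3,5-bis(benzyloxy)phenoxy]-3-[4-(benzyloxy)phenyl]-2-hydroxypropanoate | O(c1cc(OCc2ccccc2)cc(OCc2ccccc2)c1)[C@H](c1ccc(OCc2ccccc2)cc1)[C@H](O)C(=O)OCC | intermediate
17 | ethyl (2S,3R)-2-(benzyloxy)-3-[3,5-bis(benzyloxy)phenoxy]-3-[4-(benzyloxy)phenyl]propanoate | O(c1cc(OCc2ccccc2)cc(OCc2ccccc2)c1)[C@H](c1ccc(OCc2ccccc2)cc1)[C@H](OCc1ccccc1)C(=O)OCC | intermediate
18 | (2S,3R)-2-(benzyloxy)-3-[3,5-bis(benzyloxy)phenoxy]-3-[4-(benzyloxy)phenyl]propanal | O(c1cc(OCc2ccccc2)cc(OCc2ccccc2)c1)[C@H](c1ccc(OCc2ccccc2)cc1)[C@H](OCc1ccccc1)C=O | intermediate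
19 | {2,6-bis(benzyloxy)-4-[(R)-[2,2-diphenyl-7-(prop-2-en-1-yloxy)-1,3-benzodioxol-5-yl][(2R)-oxiran-2-yl]methoxy]phenyl}lithium | [Li]c1c(OCc2ccccc2)cc(O[C@H](c2cc(OCC=C)c3OC(c4ccccc4)(c4ccccc4)Oc3c2)[C@H]2CO2)cc1OCc1ccccc1 | intermediate
20 | (1RS,2R,3R)-2-(benzyloxy)-3-[3,5-bis(benzyloxy)phenoxy]-3-[4-(benzyloxy)phenyl]-1-{2,6-bis(benzyloxy)-4-[(R)-[2,2-diphenyl-7-(prop-2-en-1-yloxy)-1,3-benzodioxol-5-yl][(2R)-oxiran-2-yl]methoxy]phenyl}propan-1-ol | O(c1cc(OCc2ccccc2)cc(OCc2ccccc2)c1)[C@H](c1ccc(OCc2ccccc2)cc1)[C@H](OCc1ccccc1)C(O)c1c(OCc2ccccc2)cc(O[C@H](c2cc(OCC=C)c3OC(c4ccccc4)(c4ccccc4)Oc3c2)[C@H]2CO2)cc1OCc1ccccc1 | intermediate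
21 | (2R,3R)-3,5,7-tris(benzyloxy)-2-[4-(benzyloxy)phenyl]-4-{2,6-bis(benzyloxy)-4-[(R)-[2,2-diphenyl-7-(prop-2-en-1-yloxy)-1,3-benzodioxol-5-yl][(2R)-oxiran-2-yl]methoxy]phenyl}-3,4-dihydro-2H-chromene (4-aryl trans to 3-benzyloxy) | C(c1ccccc1)Oc1ccc(cc1)[C@H]1Oc2cc(OCc3ccccc3)cc(OCc3ccccc3)c2[C@@H]([C@H]1OCc1ccccc1)c1c(OCc2ccccc2)cc(O[C@H](c2cc(OCC=C)c3OC(c4ccccc4)(c4ccccc4)Oc3c2)[C@H]2CO2)cc1OCc1ccccc1 | intermediate
22 | (2R,3R)-5,7-bis(benzyloxy)-6-{(2R,3R)-3,5,7-tris(benzyloxy)-2-[4-(benzyloxy)phenyl]-3,4-dihydro-2H-chromen-4-yl}-2-[2,2-diphenyl-7-(prop-2-en-1-yloxy)-1,3-benzodioxol-5-yl]-3,4-dihydro-2H-chromen-3-ol (upper C4 aryl trans to C3 benzyloxy; 4β→6) | C(c1ccccc1)Oc1ccc(cc1)[C@H]1Oc2cc(OCc3ccccc3)cc(OCc3ccccc3)c2[C@@H]([C@H]1OCc1ccccc1)c1c(OCc2ccccc2)cc2O[C@H](c3cc(OCC=C)c4OC(c5ccccc5)(c5ccccc5)Oc4c3)[C@H](O)Cc2c1OCc1ccccc1 | intermediate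
23 | (2R,3R)-5,7-bis(benzyloxy)-6-{(2R,3R)-3,5,7-tris(benzyloxy)-2-[4-(benzyloxy)phenyl]-3,4-dihydro-2H-chromen-4-yl}-2-(7-hydroxy-2,2-diphenyl-1,3-benzodioxol-5-yl)-3,4-dihydro-2H-chromen-3-ol (4β→6) | C(c1ccccc1)Oc1ccc(cc1)[C@H]1Oc2cc(OCc3ccccc3)cc(OCc3ccccc3)c2[C@@H]([C@H]1OCc1ccccc1)c1c(OCc2ccccc2)cc2O[C@H](c3cc(O)c4OC(c5ccccc5)(c5ccccc5)Oc4c3)[C@H](O)Cc2c1OCc1ccccc1 | intermediate
24 | 3,4,5-tris(benzyloxy)benzoic acid | OC(=O)c1cc(OCc2ccccc2)c(OCc2ccccc2)c(OCc2ccccc2)c1 | starting material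
25 | (2R,3R)-5,7-bis(benzyloxy)-6-{(2R,3R)-3,5,7-tris(benzyloxy)-2-[4-(benzyloxy)phenyl]-3,4-dihydro-2H-chromen-4-yl}-2-(2,2-diphenyl-7-{[3,4,5-tris(benzyloxy)benzoyl]oxy}-1,3-benzodioxol-5-yl)-3,4-dihydro-2H-chromen-3-yl 3,4,5-tris(benzyloxy)benzoate (4β→6) | C(c1ccccc1)Oc1ccc(cc1)[C@H]1Oc2cc(OCc3ccccc3)cc(OCc3ccccc3)c2[C@@H]([C@H]1OCc1ccccc1)c1c(OCc2ccccc2)cc2O[C@H](c3cc(OC(=O)c4cc(OCc5ccccc5)c(OCc5ccccc5)c(OCc5ccccc5)c4)c4OC(c5ccccc5)(c5ccccc5)Oc4c3)[C@H](OC(=O)c3cc(OCc4ccccc4)c(OCc4ccccc4)c(OCc4ccccc4)c3)Cc2c1OCc1ccccc1 | intermediate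
26 | epiafzelechin-(4β→6)-epigallocatechin 3,3′-di-O-gallate = (2R,3R)-2-{3,4-dihydroxy-5-[(3,4,5-trihydroxybenzoyl)oxy]phenyl}-5,7-dihydroxy-6-[(2R,3R,4S)-3,5,7-trihydroxy-2-(4-hydroxyphenyl)-3,4-dihydro-2H-chromen-4-yl]-3,4-dihydro-2H-chromen-3-yl 3,4,5-trihydroxybenzoate | O=C(Oc1cc([C@H]2Oc3cc(O)c([C@H]4c5c(O)cc(O)cc5O[C@H](c5ccc(O)cc5)[C@@H]4O)c(O)c3C[C@H]2OC(=O)c2cc(O)c(O)c(O)c2)cc(O)c1O)c1cc(O)c(O)c(O)c1 | target

**Step count and risks**
Total steps: 17. Longest linear sequence: 11 steps (1, 2, 3, 5, 6, 7, 13, 14, 15, 16, 17).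

The three steps most likely to fail:

First, step 14, the double Friedel–Crafts closure. The ring D cation may decompose or lose its 3,4-trans preference before ring A captures it, and the epoxide may close 5-exo instead of 6-endo. The fallback separates the two closures and reverses their order. It sets out from 12, whose epoxide is cyclised alone in HFIP to the 6-bromo ring F chromanol F1. F1 is treated with n-BuLi (2.1 equiv, THF, −78 °C; alkoxide formation then bromine–lithium exchange) and aldehyde 18 to give the ring-F-closed carbinol F2. Brief exposure of F2 to HFIP then closes ring C alone, and the route is rejoined at 22.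

Second, step 13, the aryllithium union. The aryllithium may attack its own epoxide intermolecularly or enolise the α-alkoxy aldehyde. The fallback makes the C4–ring D bond before any epoxide exists. It sets out from 8, which is converted with NaH and then n-BuLi (THF, −78 °C) into the phenoxide aryllithium and added to 18 to give the phenolic carbinol F3. The phenoxide of F3 opens glycidic ester 6 (Cs2CO3, DMF) to the hydroxy ester F4, LiBH4 reduces F4 to the triol F5, and NaH/N-tosylimidazole closes the terminal epoxide. The route is rejoined at 20, so step 14 is unchanged.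

Third, step 3, the Jacobsen epoxidation of the very electron-rich Z-cinnamate 5, where the ee may be low and the radical pathway may leak to the trans-epoxide. The fallback uses hydroxyl-directed epoxidation. It sets out from 5, which is reduced with i-Bu2AlH to the (Z)-allylic alcohol F6. Sharpless asymmetric epoxidation (Ti(Oi-Pr)4, D-(−)-diethyl tartrate, t-BuOOH, 4 Å molecular sieves, CH2Cl2, −20 °C) gives the (2R,3S)-cis-epoxy alcohol F7. Opening of F7 at the benzylic carbon by the sodium phenoxide of 8 (aq. NaOH, dioxane, 70 °C, inversion) gives the diol directly, and the route is rejoined at 10.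

**Further compounds**
F1 | step 14 | (2R,3R)-5,7-bis(benzyloxy)-6-bromo-2-[2,2-diphenyl-7-(prop-2-en-1-yloxy)-1,3-benzodioxol-5-yl]-3,4-dihydro-2H-chromen-3-ol | Brc1c(OCc2ccccc2)cc2O[C@H](c3cc(OCC=C)c4OC(c5ccccc5)(c5ccccc5)Oc4c3)[C@H](O)Cc2c1OCc1ccccc1
F2 | step 14 | (1RS,2R,3R)-2-(benzyloxy)-3-[3,5-bis(benzyloxy)phenoxy]-3-[4-(benzyloxy)phenyl]-1-{(2R,3R)-5,7-bis(benzyloxy)-2-[2,2-diphenyl-7-(prop-2-en-1-yloxy)-1,3-benzodioxol-5-yl]-3-hydroxy-3,4-dihydro-2H-chromen-6-yl}propan-1-ol | O(c1cc(OCc2ccccc2)cc(OCc2ccccc2)c1)[C@H](c1ccc(OCc2ccccc2)cc1)[C@H](OCc1ccccc1)C(O)c1c(OCc2ccccc2)cc2O[C@H](c3cc(OCC=C)c4OC(c5ccccc5)(c5ccccc5)Oc4c3)[C@H](O)Cc2c1OCc1ccccc1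
F3 | step 13 | (1RS,2R,3R)-2-(benzyloxy)-3-[3,5-bis(benzyloxy)phenoxy]-3-[4-(benzyloxy)phenyl]-1-[2,6-bis(benzyloxy)-4-hydroxyphenyl]propan-1-ol | O(c1cc(OCc2ccccc2)cc(OCc2ccccc2)c1)[C@H](c1ccc(OCc2ccccc2)cc1)[C@H](OCc1ccccc1)C(O)c1c(OCc2ccccc2)cc(O)cc1OCc1ccccc1
F4 | step 13 | ethyl (2S,3R)-3-{3,5-bis(benzyloxy)-4-[(1RS,2R,3R)-2-(benzyloxy)-3-[3,5-bis(benzyloxy)phenoxy]-3-[4-(benzyloxy)phenyl]-1-hydroxypropyl]phenoxy}-3-[2,2-diphenyl-7-(prop-2-en-1-yloxy)-1,3-benzodioxol-5-yl]-2-hydroxypropanoate | O(c1cc(OCc2ccccc2)cc(OCc2ccccc2)c1)[C@H](c1ccc(OCc2ccccc2)cc1)[C@H](OCc1ccccc1)C(O)c1c(OCc2ccccc2)cc(O[C@H](c2cc(OCC=C)c3OC(c4ccccc4)(c4ccccc4)Oc3c2)[C@H](O)C(=O)OCC)cc1OCc1ccccc1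
F5 | step 13 | (2R,3R)-3-{3,5-bis(benzyloxy)-4-[(1RS,2R,3R)-2-(benzyloxy)-3-[3,5-bis(benzyloxy)phenoxy]-3-[4-(benzyloxy)phenyl]-1-hydroxypropyl]phenoxy}-3-[2,2-diphenyl-7-(prop-2-en-1-yloxy)-1,3-benzodioxol-5-yl]propane-1,2-diol | O(c1cc(OCc2ccccc2)cc(OCc2ccccc2)c1)[C@H](c1ccc(OCc2ccccc2)cc1)[C@H](OCc1ccccc1)C(O)c1c(OCc2ccccc2)cc(O[C@H](c2cc(OCC=C)c3OC(c4ccccc4)(c4ccccc4)Oc3c2)[C@H](O)CO)cc1OCc1ccccc1
F6 | step 3 | (2Z)-3-[2,2-diphenyl-7-(prop-2-en-1-yloxy)-1,3-benzodioxol-5-yl]prop-2-en-1-ol | OC/C=C\c1cc(OCC=C)c2OC(c3ccccc3)(c3ccccc3)Oc2c1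
F7 | step 3 | {(2R,3S)-3-[2,2-diphenyl-7-(prop-2-en-1-yloxy)-1,3-benzodioxol-5-yl]oxiran-2-yl}methanol | OC[C@H]1O[C@H]1c1cc(OCC=C)c2OC(c3ccccc3)(c3ccccc3)Oc2c1
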